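**Retrosynthetic overview**

- Numbering (spiro[4.5]decane): C1 = CH–O-isobutyryl, C3 = CH–isopropenyl, C5 = spiro C, C6 = C(Me)=, C8 = C=O, C9 = CH–OAc, C10 = CH–Me.
- 13 ⇒ 12 by α′-acetoxylation (C9); 12 ⇒ pseudo-symmetric spirodienone ester 10 by a desymmetrising 1,4-reduction that sets C5 and C10 together.
- 10 ⇒ dienedione 7 by catalyst-controlled ketone reduction (C1) and acylation.
- 7 (one stereocentre, C3) ⇒ acyclic keto ester 3 + pent-3-yn-2-one 4 in one pot: C1–C5 (Claisen, cyclopentanone first), C5–C10 (Michael), C6=C7 (aldol condensation, cyclohexadienone second).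
- 3 ⇒ (S)-limonene 1 by selective ozonolysis of the ring alkene; C3 comes from the chiral pool.

Assumption: (S)-DTBM-SEGPHOS is taken as the ligand antipode that delivers hydride to the required face, by analogy with its sense on isophorone; if a test run shows the opposite sense, the (R)-ligand is used in step 5.

**Step 1**
Reactants: 1 (S)-(−)-limonene
Product: 3 methyl (3S)-6-oxo-3-(prop-1-en-2-yl)heptanoate, via methoxy-hydroperoxide 2 (not isolated)
Conditions: O3 (1.0 equiv, Sudan Red 7B end point), NaHCO3, CH2Cl2/MeOH 5:1, −78 °C; then Ac2O, Et3N, 0 °C → rt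
Reagents that add atoms: ozone O=[O+][O-]; methanol CO
Why: Chemoselective ozonolysis of the electron-rich trisubstituted ring alkene (the isopropenyl group reacts much more slowly and the dye end point stops the ozone feed), Criegee cleavage in MeOH to the ketone plus α-methoxy hydroperoxide 2, and Ac2O/Et3N dehydration to the methyl ester (Schreiber terminus-differentiating ozonolysis); the C3 stereocentre is carried over unchanged from limonene.

**Step 2**
Reactants: 3 methyl (3S)-6-oxo-3-(prop-1-en-2-yl)heptanoate; 4 pent-3-yn-2-one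
Product: 7 (3S)-6,10-dimethyl-3-(prop-1-en-2-yl)spiro[4.5]deca-6,9-diene-1,8-dione, via β-diketone 5 (not isolated), via Michael adduct 6 (not isolated)
Conditions: KOt-Bu (1.1 equiv), THF, 0 °C → rt, MeOH stripped; 4 (1.15 equiv), THF/t-BuOH, 0 °C; KOt-Bu (2.2 equiv), 0 °C → rt; AcOH (one pot)
Reagents that add atoms: none
Why: Proposed new method: Claisen (Dieckmann-type) acylation of the ketone α-carbon by the ester closes the cyclopentanone as diketonate 5, which adds to the ynone (Michael addition) to give 6 with the quaternary carbon in place; with two further equivalents of base the cyclopentanone (at C2) and the enone are both enolised, so the acetyl group is the only electrophilic carbonyl left for the cross-conjugated C7 enolate, and 6-(enolendo)-exo-trig aldol addition followed by E1cB loss of water gives the cross-conjugated spirodienone (closest known types: cyclisation of ε-keto esters to 2-acetylcyclopentanones, Michael addition of β-diketones to alkynones, Robinson-type spiroannulation of 2-acylcycloalkanones); no new stereocentre forms because the two dienone arms are identical, and the enone geometry equilibrates through the extended enolate.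

**Step 3**
Reactants: 7 (3S)-6,10-dimethyl-3-(prop-1-en-2-yl)spiro[4.5]deca-6,9-diene-1,8-dione
Product: 9 (1R,3S)-1-hydroxy-6,10-dimethyl-3-(prop-1-en-2-yl)spiro[4.5]deca-6,9-dien-8-one, via catecholborate ester 8 (not isolated)
Conditions: (S)-Me-CBS (0.2 equiv), catecholborane (1.5 equiv), toluene, −78 °C; then MeOH, pH 7 buffer
Reagents that add atoms: none
Why: Corey–Bakshi–Shibata reduction: the saturated cyclopentanone is far more electrophilic than the cross-conjugated dienone carbonyl (compare selective 17-ketone reduction of steroidal 1,4-dien-3-ones), catecholborane at −78 °C leaves the isopropenyl group alone, and the (S)-oxazaborolidine reads the quaternary spiro carbon as large and C2H2 as small, giving the (1R) alcohol under catalyst control regardless of the remote C3 centre.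

**Step 4**
Reactants: 9 (1R,3S)-1-hydroxy-6,10-dimethyl-3-(prop-1-en-2-yl)spiro[4.5]deca-6,9-dien-8-one
Product: 10 (1R,3S)-6,10-dimethyl-8-oxo-3-(prop-1-en-2-yl)spiro[4.5]deca-6,9-dien-1-yl 2-methylpropanoate
Conditions: (i-PrCO)2O (1.5 equiv), DMAP (0.1 equiv), pyridine, CH2Cl2, 0 °C
Reagents that add atoms: isobutyric anhydride CC(C)C(=O)OC(=O)C(C)C
Why: DMAP-catalysed acylation under weakly basic conditions, done at once because the free carbinol next to a 4,4-disubstituted cyclohexadienone can fragment (retro-aldol with aromatisation) under stronger base; no stereocentre is touched.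

**Step 5**
Reactants: 10 (1R,3S)-6,10-dimethyl-8-oxo-3-(prop-1-en-2-yl)spiro[4.5]deca-6,9-dien-1-yl 2-methylpropanoate
Product: 12 (1R,3S,5R,10R)-6,10-dimethyl-8-oxo-3-(prop-1-en-2-yl)spiro[4.5]dec-6-en-1-yl 2-methylpropanoate, via silyl dienol ether 11 (not isolated)
Conditions: Cu(OAc)2·H2O (3 mol%), (S)-DTBM-SEGPHOS (3 mol%), (MeO)2MeSiH (2 equiv), toluene, 0 °C → rt; then 0.5 M HCl, THF, 0 °C
Reagents that add atoms: none
Why: Ligand-accelerated CuH 1,4-reduction (Buchwald/Lipshutz asymmetric conjugate reduction of β,β-disubstituted cyclic enones) used to desymmetrise the dienone: hydride goes to C10 on the C4 face (opposite the acyloxy-bearing C1) of the arm remote from the isopropenyl group, with the chiral ligand reinforcing this arm and face choice, so the C10 methyl ends cis to C1 and C5 becomes stereogenic (5R) in the same event; silyl dienol ether 11 cannot be reduced again and hydrolyses to the enone on work-up.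

**Step 6**
Reactants: 12 (1R,3S,5R,10R)-6,10-dimethyl-8-oxo-3-(prop-1-en-2-yl)spiro[4.5]dec-6-en-1-yl 2-methylpropanoate
Product: 13 (1R,3S,5R,9R,10S)-9-acetoxy-6,10-dimethyl-8-oxo-3-(prop-1-en-2-yl)spiro[4.5]dec-6-en-1-yl 2-methylpropanoate
Conditions: Mn(OAc)3·2H2O (3 equiv), benzene, reflux (Dean–Stark)
Reagents that add atoms: manganese(III) acetate CC(=O)[O-].CC(=O)[O-].CC(=O)[O-].[Mn+3]
Why: Mn(OAc)3 α′-acetoxylation of an enone (as for carvone, which also carries an isopropenyl group): C9 is the only enolisable α′ position, acetate is delivered anti to the adjacent C10 methyl, and the epimerisable α-acetoxy ketone also settles as the trans (9R) isomer.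

**Compound list**

1 | (S)-(−)-limonene, (4S)-1-methyl-4-(prop-1-en-2-yl)cyclohex-1-ene | CC1=CC[C@H](CC1)C(C)=C | starting material
2 | (5S)-7-hydroperoxy-7-methoxy-5-(prop-1-en-2-yl)heptan-2-one (C7 epimers) | COC(OO)C[C@H](CCC(C)=O)C(C)=C | intermediate
3 | methyl (3S)-6-oxo-3-(prop-1-en-2-yl)heptanoate | COC(=O)C[C@H](CCC(C)=O)C(C)=C | intermediate
4 | pent-3-yn-2-one | CC#CC(C)=O | starting material
5 | (4S)-2-acetyl-4-(prop-1-en-2-yl)cyclopentan-1-one (potassium enolate in the flask; C2 not fixed) | CC(=O)C1C[C@H](C(C)=C)CC1=O | intermediate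
6 | (4S)-2-acetyl-2-(4-oxopent-2-en-2-yl)-4-(prop-1-en-2-yl)cyclopentan-1-one (E/Z and C2 mixture) | CC(=O)C=C(C)C1(C(C)=O)C[C@H](C(C)=C)CC1=O | intermediate
7 | (3S)-6,10-dimethyl-3-(prop-1-en-2-yl)spiro[4.5]deca-6,9-diene-1,8-dione | CC1=CC(=O)C=C(C)C12C[C@H](C(C)=C)CC2=O | intermediate
8 | 2-{[(1R,3S)-6,10-dimethyl-8-oxo-3-(prop-1-en-2-yl)spiro[4.5]deca-6,9-dien-1-yl]oxy}-1,3,2-benzodioxaborole | CC1=CC(=O)C=C(C)C12C[C@H](C(C)=C)C[C@H]2OB3Oc4ccccc4O3 | intermediate
9 | (1R,3S)-1-hydroxy-6,10-dimethyl-3-(prop-1-en-2-yl)spiro[4.5]deca-6,9-dien-8-one | CC1=CC(=O)C=C(C)C12C[C@H](C(C)=C)C[C@H]2O | intermediate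
10 | (1R,3S)-6,10-dimethyl-8-oxo-3-(prop-1-en-2-yl)spiro[4.5]deca-6,9-dien-1-yl 2-methylpropanoate | CC1=CC(=O)C=C(C)C12C[C@H](C(C)=C)C[C@H]2OC(=O)C(C)C | intermediate
11 | (1R,3S,5R,10R)-8-[dimethoxy(methyl)silyloxy]-6,10-dimethyl-3-(prop-1-en-2-yl)spiro[4.5]deca-6,8-dien-1-yl 2-methylpropanoate | C=C(C)[C@@H]1C[C@@H](OC(=O)C(C)C)[C@@]2(C1)C(C)=CC(O[Si](C)(OC)OC)=C[C@H]2C | intermediate
12 | (1R,3S,5R,10R)-6,10-dimethyl-8-oxo-3-(prop-1-en-2-yl)spiro[4.5]dec-6-en-1-yl 2-methylpropanoate | C=C(C)[C@@H]1C[C@@H](OC(=O)C(C)C)[C@@]2(C1)C(C)=CC(=O)C[C@H]2C | intermediate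
13 | (1R,3S,5R,9R,10S)-9-acetoxy-6,10-dimethyl-8-oxo-3-(prop-1-en-2-yl)spiro[4.5]dec-6-en-1-yl 2-methylpropanoate | C=C(C)[C@@H]1C[C@@H](OC(=O)C(C)C)[C@@]2(C1)C(C)=CC(=O)[C@H](OC(C)=O)[C@H]2C | target

**Total step count:** 6. **Longest linear sequence:** 6.

**Steps most likely to fail**

Step 2 (highest risk). The aldol stage may close on the cyclopentanone carbonyl instead of the acetyl group, giving a fused hydrindadienone (Hajos–Parrish-type closure). Methoxide can also open 6 or 7 by retro-Claisen cleavage, which for 7 is driven by aromatisation. The fallback sets out from 3 and returns at 7; it builds the six-membered ring first, while C1 is still an ester. A base-free Robinson annulation of 3 with (E)-pent-3-en-2-one (pyrrolidine enamine, then AcOH/NaOAc; base is avoided so the Claisen cannot intervene) gives methyl (3S)-4-(2,6-dimethyl-4-oxocyclohex-2-en-1-yl)-3-(prop-1-en-2-yl)butanoate F4 as a mixture of ring diastereomers. KHMDS (2.2 equiv, THF, −78 → 0 °C) then closes the cyclopentanone by γ-acylation of the dienolate (vinylogous Dieckmann; α-attack would need a bridged seven-membered ring), giving (3S)-6,10-dimethyl-3-(prop-1-en-2-yl)spiro[4.5]dec-6-ene-1,8-dione F5. DDQ in refluxing dioxane (the steroidal 4-en-3-one → 1,4-dien-3-one transformation) removes the C10 stereocentre and gives 7.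

Step 5. The β-carbon sits next to the quaternary spiro carbon, so the reduction may be slow, and the arm selection rests on the ligand plus a remote isopropenyl group. The fallback sets out from 10 and returns at 12; it reduces both arms and then desymmetrises by deprotonation. Achiral CuH (Stryker's reagent or (BDP)CuH, PMHS, t-BuOH) reduces both enone units from the C4 face to give (1R,3S)-6,10-dimethyl-8-oxo-3-(prop-1-en-2-yl)spiro[4.5]decan-1-yl 2-methylpropanoate with both methyl groups on the C1 face F6. A chiral lithium amide (lithium bis(1-phenylethyl)amide, TMSCl in situ, THF, −100 °C), of the kind that discriminates the two α-CH2 groups of cis-3,5-dimethylcyclohexanone, removes the C7 proton to give the C7=C8 trimethylsilyl enol ether F7. Saegusa oxidation (Pd(OAc)2, 1 equiv, MeCN) restores the C6=C7 double bond and gives 12.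

Step 1. Ozone can also attack the isopropenyl group, and the ester only forms if the Criegee cleavage places the carbonyl oxide on the former CH carbon. The fallback sets out from 1 and returns at 3; it marks the ring alkene by epoxidation before cleaving it. mCPBA (1.0 equiv, CH2Cl2, 0 °C) epoxidises only the trisubstituted alkene to give (4S)-limonene 1,2-oxide F1 (cis/trans mixture). H5IO6 in aqueous THF cleaves it to (3S)-6-oxo-3-(prop-1-en-2-yl)heptanal F2. Pinnick oxidation (NaClO2, NaH2PO4, 2-methyl-2-butene) gives (3S)-6-oxo-3-(prop-1-en-2-yl)heptanoic acid F3, and TMSCHN2 in MeOH/toluene gives 3.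

**Further compounds**

F1 | step 1 | (4S)-limonene 1,2-oxide (cis/trans mixture) | CC12CC[C@@H](CC1O2)C(C)=C
F2 | step 1 | (3S)-6-oxo-3-(prop-1-en-2-yl)heptanal | O=CC[C@H](CCC(C)=O)C(C)=C
F3 | step 1 | (3S)-6-oxo-3-(prop-1-en-2-yl)heptanoic acid | OC(=O)C[C@H](CCC(C)=O)C(C)=C
F4 | step 2 | methyl (3S)-4-(2,6-dimethyl-4-oxocyclohex-2-en-1-yl)-3-(prop-1-en-2-yl)butanoate (ring diastereomers) | COC(=O)C[C@H](CC1C(C)=CC(=O)CC1C)C(C)=C
F5 | step 2 | (3S)-6,10-dimethyl-3-(prop-1-en-2-yl)spiro[4.5]dec-6-ene-1,8-dione (C5/C10 mixture) | CC1=CC(=O)CC(C)C12C[C@H](C(C)=C)CC2=O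
F6 | step 5 | (1R,3S)-6,10-dimethyl-8-oxo-3-(prop-1-en-2-yl)spiro[4.5]decan-1-yl 2-methylpropanoate, both methyls cis to C1 | C=C(C)[C@@H]1C[C@@H](OC(=O)C(C)C)[C@@]2(C1)[C@@H](C)CC(=O)C[C@H]2C
F7 | step 5 | (1R,3S)-6,10-dimethyl-3-(prop-1-en-2-yl)-8-(trimethylsilyloxy)spiro[4.5]dec-7-en-1-yl 2-methylpropanoate, both methyls cis to C1 | C=C(C)[C@@H]1C[C@@H](OC(=O)C(C)C)[C@@]2(C1)[C@@H](C)C=C(O[Si](C)(C)C)C[C@H]2C
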